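**Plan**

- Retrosynthesis: the three aryl O–benzyl bonds are cut last. The hydroxy-ketone arm on ring B is cut at its CH–C(=O) and CH2–O bonds (vinylarene, aroyl chloride, boron), and the vinyl group at the aryl–C bond (aryl bromide). The C3 benzyl is taken back to a C3=CH arylidene, and the lactone is cut at O1–C2 and C2–C3, releasing CO and a 4-aryl-but-3-yn-1-ol. The alkynol is cut at the alkyne–ring B bond and at the alkyne C–C bond, back to a desymmetrised 2-(arylmethyl)propane-1,3-diol from O-benzylvanillin and diethyl malonate.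
- Feature used: carbonyl carbon C2 lies between ring oxygen O1 and C3, and C3 carries the benzylic carbon leading to ring B. A hydroxyl on C5 and an alkyne from C3 to the ring B carbon therefore flank the site where CO must go.
- Forward: the ring A chain is built first (steps 1–8), ring B is joined by Sonogashira coupling, and the lactone (the only ring made) closes by cyclocarbonylation. Conjugate reduction and epimerisation, vinylation, borylacylation bringing ring C, C–B oxidation and debenzylation follow.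
- Stereochemistry: C4 comes from a lipase desymmetrisation of the prochiral diol, C3 from base equilibration to trans relative to C4, and the side-chain centre from the chiral copper catalyst of the borylacylation.

Key step: step 13

Remark (assumption): lipase PS acetylation of the 2-(arylmethyl)propane-1,3-diol is taken to favour the arm that gives the (R)-monoacetate 6. This sense has to be confirmed on the first batch; hydrolysis of the diacetate with the same enzyme would give the mirror-image monoacetate.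

Numbering used: lactone O1, C2 (carbonyl), C3, C4, C5. Ring A is the aryl of the C4 benzyl, ring B the aryl of the C3 benzyl, ring C the aroyl ring.

**Route**

Step 1
Reactants: 1 4-(benzyloxy)-3-methoxybenzaldehyde; 2 diethyl malonate
Product: 3 diethyl 2-(4-benzyloxy-3-methoxybenzylidene)malonate
Conditions: piperidine (cat.), AcOH (cat.), toluene, reflux, Dean–Stark
Reagents that add atoms: none
Why: Knoevenagel condensation of an aryl aldehyde with a malonate, driven to completion by removal of water.

Step 2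
Reactants: 3 diethyl 2-(4-benzyloxy-3-methoxybenzylidene)malonate
Product: 4 diethyl 2-(4-benzyloxy-3-methoxybenzyl)malonate
Conditions: NaBH4, EtOH, 0 °C
Reagents that add atoms: none
Why: Conjugate hydride reduction of an arylidene malonate, whose doubly activated alkene should be reduced well before the esters while the benzyl ether is inert.

Step 3
Reactants: 4 diethyl 2-(4-benzyloxy-3-methoxybenzyl)malonate
Product: 5 2-(4-benzyloxy-3-methoxybenzyl)propane-1,3-diol
Conditions: LiAlH4, THF, 0 °C to rt; aqueous NaOH work-up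
Reagents that add atoms: none
Why: LiAlH4 reduction of both esters should give the prochiral 1,3-diol.

Step 4
Reactants: 5 2-(4-benzyloxy-3-methoxybenzyl)propane-1,3-diol
Product: 6 (R)-2-(4-benzyloxy-3-methoxybenzyl)-3-hydroxypropyl acetate
Conditions: lipase PS (Burkholderia cepacia), vinyl acetate, i-Pr2O, rt
Reagents that add atoms: vinyl acetate, CC(=O)OC=C
Why: Lipase-catalysed enantiotopic-group-selective transesterification (desymmetrisation) with an irreversible acyl donor, in which the enzyme pocket distinguishes the two hydroxymethyl arms and so fixes the carbon that becomes C4.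

Step 5
Reactants: 6 (R)-2-(4-benzyloxy-3-methoxybenzyl)-3-hydroxypropyl acetate
Product: 7 (S)-2-(4-benzyloxy-3-methoxybenzyl)-3-(tert-butyldiphenylsilyloxy)propyl acetate
Conditions: TBDPSCl, imidazole, CH2Cl2, 0 °C to rt
Reagents that add atoms: tert-butyl(chloro)diphenylsilane, CC(C)(C)[Si](Cl)(c1ccccc1)c1ccccc1
Why: Imidazole-mediated silylation of the free primary alcohol, with the bulky TBDPS group chosen because it should not migrate to the neighbouring oxygen in the next basic step and scramble the two arms.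

Step 6
Reactants: 7 (S)-2-(4-benzyloxy-3-methoxybenzyl)-3-(tert-butyldiphenylsilyloxy)propyl acetate
Product: 8 (S)-2-(4-benzyloxy-3-methoxybenzyl)-3-(tert-butyldiphenylsilyloxy)propan-1-ol
Conditions: K2CO3 (cat.), MeOH, 0 °C
Reagents that add atoms: none
Why: Carbonate-catalysed methanolysis (transesterification) of the acetate should free the arm destined to become the alkyne while the silyl ether stays in place.

Step 7
Reactants: 8 (S)-2-(4-benzyloxy-3-methoxybenzyl)-3-(tert-butyldiphenylsilyloxy)propan-1-ol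
Product: 9 (R)-2-(4-benzyloxy-3-methoxybenzyl)-3-(tert-butyldiphenylsilyloxy)propanal
Conditions: Dess–Martin periodinane, CH2Cl2, 0 °C to rt; used crude
Reagents that add atoms: none
Why: Dess–Martin oxidation under near-neutral conditions should give the α-branched aldehyde without epimerisation, provided it is carried on at once.

Step 8
Reactants: 9 (R)-2-(4-benzyloxy-3-methoxybenzyl)-3-(tert-butyldiphenylsilyloxy)propanal
Product: 10 (S)-[2-(4-benzyloxy-3-methoxybenzyl)but-3-ynyloxy](tert-butyl)diphenylsilane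
Conditions: dimethyl (1-diazo-2-oxopropyl)phosphonate, K2CO3, MeOH, 0 °C to rt
Reagents that add atoms: dimethyl (1-diazo-2-oxopropyl)phosphonate, COP(=O)(OC)C(=[N+]=[N-])C(C)=O
Why: Seyferth–Gilbert homologation in its Ohira–Bestmann form should turn the aldehyde into the terminal alkyne through a diazoalkene and alkylidene-carbene 1,2-shift, under conditions mild enough for β-silyloxy α-branched aldehydes to keep their configuration.

Step 9
Reactants: 11 2-bromo-6-methoxyphenol
Product: 12 2-bromo-4-iodo-6-methoxyphenol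
Conditions: N-iodosuccinimide, TsOH·H2O (cat.), MeCN, rt
Reagents that add atoms: N-iodosuccinimide, O=C1CCC(=O)N1I
Why: Electrophilic aromatic iodination directed para by the hydroxyl, both ortho positions being blocked by Br and OMe.

Step 10
Reactants: 12 2-bromo-4-iodo-6-methoxyphenol
Product: 13 2-benzyloxy-1-bromo-5-iodo-3-methoxybenzene
Conditions: BnBr, K2CO3, DMF, 50 °C
Reagents that add atoms: benzyl bromide, BrCc1ccccc1
Why: Williamson ether synthesis on the phenoxide.

Step 11
Reactants: 10 (S)-[2-(4-benzyloxy-3-methoxybenzyl)but-3-ynyloxy](tert-butyl)diphenylsilane; 13 2-benzyloxy-1-bromo-5-iodo-3-methoxybenzene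
Product: 14 (S)-[2-(4-benzyloxy-3-methoxybenzyl)-4-(4-benzyloxy-3-bromo-5-methoxyphenyl)but-3-ynyloxy](tert-butyl)diphenylsilane
Conditions: PdCl2(PPh3)2 (cat.), CuI (cat.), Et3N, THF, rt
Reagents that add atoms: none
Why: Sonogashira coupling, in which zerovalent palladium should insert into the C–I bond far faster than into the flanked, electron-rich C–Br bond at room temperature.

Step 12
Reactants: 14 (S)-[2-(4-benzyloxy-3-methoxybenzyl)-4-(4-benzyloxy-3-bromo-5-methoxyphenyl)but-3-ynyloxy](tert-butyl)diphenylsilane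
Product: 15 (S)-2-(4-benzyloxy-3-methoxybenzyl)-4-(4-benzyloxy-3-bromo-5-methoxyphenyl)but-3-yn-1-ol
Conditions: TBAF, THF, 0 °C to rt
Reagents that add atoms: none
Why: Fluoride-mediated cleavage of the silyl ether should free the homopropargylic hydroxyl without touching the alkyne, the bromide or the benzyl ethers.

Step 13
Reactants: 15 (S)-2-(4-benzyloxy-3-methoxybenzyl)-4-(4-benzyloxy-3-bromo-5-methoxyphenyl)but-3-yn-1-ol; 16 carbon monoxide
Product: 17 (3E,4S)-3-(4-benzyloxy-3-bromo-5-methoxybenzylidene)-4-(4-benzyloxy-3-methoxybenzyl)oxolan-2-one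
Conditions: PdCl2(PPh3)2 (5 mol%), SnCl2 (5 mol%), CO (8 bar), MeCN, 75 °C
Reagents that add atoms: none
Why: The hydroxyl adds to CO bound to divalent palladium (PdCl2(PPh3)2 made more electrophilic by SnCl2) to give an alkoxycarbonyl–palladium species, which adds syn across the tethered alkyne with the acyl carbon bonding to the proximal alkyne carbon, and protonolysis of the vinyl–palladium bond with retention by the HCl formed releases the lactone and the divalent catalyst. The closest known reaction is the PdCl2/SnCl2/phosphine cyclocarbonylation of but-3-yn-1-ols, internal ones included, to α-methylene and (E)-α-alkylidene γ-butyrolactones. The lactone closes in the 5-exo-dig mode (C2–C3 bond formed, distal alkyne carbon left exocyclic), which should be preferred over 6-endo closure to a dihydropyranone. No stereocentre is created: the E geometry follows from syn addition and retentive protonolysis, and C4 is untouched because the medium is not basic. The step needs selectivity for the alkyne over the aryl C–Br bond, which the absence of zerovalent palladium and the flanked, electron-rich bromide should secure, and preference for the carbonylative path over direct 5-endo attack of the hydroxyl on the alkyne, which the CO pressure should secure.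

Step 14
Reactants: 17 (3E,4S)-3-(4-benzyloxy-3-bromo-5-methoxybenzylidene)-4-(4-benzyloxy-3-methoxybenzyl)oxolan-2-one
Product: 19 (3S,4S)-trans-3-(4-benzyloxy-3-bromo-5-methoxybenzyl)-4-(4-benzyloxy-3-methoxybenzyl)oxolan-2-one, via cis-lactone 18 (not isolated)
Conditions: [(Ph3P)CuH]6 (0.4 equiv), degassed wet toluene, rt; silica plug; then DBU, toluene, 80 °C
Reagents that add atoms: none
Why: Conjugate reduction with Stryker reagent (hydride from copper to the benzylic β-carbon, copper enolate protonated by water) should leave the aryl bromide and benzyl ethers alone, and DBU then epimerises C3 through the lactone enolate to the thermodynamically preferred trans arrangement relative to the fixed C4 centre.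

Step 15
Reactants: 19 (3S,4S)-trans-3-(4-benzyloxy-3-bromo-5-methoxybenzyl)-4-(4-benzyloxy-3-methoxybenzyl)oxolan-2-one
Product: 20 (3S,4S)-3-(4-benzyloxy-3-ethenyl-5-methoxybenzyl)-4-(4-benzyloxy-3-methoxybenzyl)oxolan-2-one
Conditions: tributyl(vinyl)stannane, Pd(PPh3)4 (cat.), toluene, 100 °C
Reagents that add atoms: tributyl(vinyl)stannane, C=C[Sn](CCCC)(CCCC)CCCC
Why: Stille vinylation of the aryl bromide under neutral conditions, which the lactone and its trans centres should tolerate.

Step 16
Reactants: 21 4-(benzyloxy)-3-methoxybenzoic acid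
Product: 22 4-(benzyloxy)-3-methoxybenzoyl chloride
Conditions: (COCl)2, DMF (cat.), CH2Cl2, 0 °C to rt; used crude
Reagents that add atoms: oxalyl chloride, O=C(Cl)C(=O)Cl
Why: Acid chloride formation through Vilsmeier-type activation of the carboxylic acid.

Step 17
Reactants: 20 (3S,4S)-3-(4-benzyloxy-3-ethenyl-5-methoxybenzyl)-4-(4-benzyloxy-3-methoxybenzyl)oxolan-2-one; 22 4-(benzyloxy)-3-methoxybenzoyl chloride
Product: 23 (3S,4S)-3-{4-benzyloxy-3-[(2R)-1-(4-benzyloxy-3-methoxyphenyl)-1-oxo-3-(4,4,5,5-tetramethyl-1,3,2-dioxaborolan-2-yl)propan-2-yl]-5-methoxybenzyl}-4-(4-benzyloxy-3-methoxybenzyl)oxolan-2-one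
Conditions: CuCl (5 mol%), Ph-BPE (6 mol%, the antipode that gives the 2R boronate, fixed in a trial run), B2pin2, NaOt-Bu, THF, rt; 22 added last
Reagents that add atoms: bis(pinacolato)diboron, CC1(C)OB(OC1(C)C)B1OC(C)(C)C(C)(C)O1
Why: Copper-catalysed enantioselective borylacylation of a vinylarene, in which the chiral bisphosphine–Cu–Bpin species adds across the vinyl group with boron at the terminal carbon and the benzylic copper formed is acylated by the aroyl chloride, so that the ligand sets the new benzylic centre under reagent control.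

Step 18
Reactants: 23 the β-boryl ketone of step 17
Product: 24 (3S,4S)-3-{4-benzyloxy-3-[(2S)-1-(4-benzyloxy-3-methoxyphenyl)-3-hydroxy-1-oxopropan-2-yl]-5-methoxybenzyl}-4-(4-benzyloxy-3-methoxybenzyl)oxolan-2-one
Conditions: NaBO3·4H2O, THF/H2O, 0 °C
Reagents that add atoms: sodium perborate tetrahydrate (NaBO3·4H2O, drawn as the dimeric peroxoborate), [Na+].[Na+].O[B-]1(O)OO[B-](O)(O)OO1
Why: Perborate oxidation of the C–B bond (1,2-shift of the primary carbon from boron to oxygen) should convert CH2–Bpin into CH2OH without involving the adjacent stereocentre, the cold and only mildly basic medium limiting enolisation.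

Step 19
Reactants: 24 the tribenzyl β-hydroxy ketone of step 18
Product: 25 (3S,4S)-3-{4-hydroxy-3-[(2S)-3-hydroxy-1-(4-hydroxy-3-methoxyphenyl)-1-oxopropan-2-yl]-5-methoxybenzyl}-4-(4-hydroxy-3-methoxybenzyl)oxolan-2-one (CNP0281222.1)
Conditions: H2 (1 atm), Pd/C, EtOAc/EtOH, rt
Reagents that add atoms: none
Why: Catalytic hydrogenolysis of the three aryl benzyl ethers in a neutral medium, which should spare the β-hydroxy ketone because the electron-rich aryl ketone is reduced far more slowly than O-benzyl groups are cleaved.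

**Compound list**

1 | 4-(benzyloxy)-3-methoxybenzaldehyde | COc1cc(C=O)ccc1OCc1ccccc1 | starting material
2 | diethyl malonate | CCOC(=O)CC(=O)OCC | starting material
3 | diethyl 2-(4-benzyloxy-3-methoxybenzylidene)malonate | CCOC(=O)C(=Cc1ccc(OCc2ccccc2)c(OC)c1)C(=O)OCC | intermediate
4 | diethyl 2-(4-benzyloxy-3-methoxybenzyl)malonate | CCOC(=O)C(Cc1ccc(OCc2ccccc2)c(OC)c1)C(=O)OCC | intermediate
5 | 2-(4-benzyloxy-3-methoxybenzyl)propane-1,3-diol | OCC(CO)Cc1ccc(OCc2ccccc2)c(OC)c1 | intermediate
6 | (R)-2-(4-benzyloxy-3-methoxybenzyl)-3-hydroxypropyl acetate | CC(=O)OC[C@@H](CO)Cc1ccc(OCc2ccccc2)c(OC)c1 | intermediate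
7 | (S)-2-(4-benzyloxy-3-methoxybenzyl)-3-(tert-butyldiphenylsilyloxy)propyl acetate | CC(=O)OC[C@@H](CO[Si](c1ccccc1)(c1ccccc1)C(C)(C)C)Cc1ccc(OCc2ccccc2)c(OC)c1 | intermediate
8 | (S)-2-(4-benzyloxy-3-methoxybenzyl)-3-(tert-butyldiphenylsilyloxy)propan-1-ol | OC[C@@H](CO[Si](c1ccccc1)(c1ccccc1)C(C)(C)C)Cc1ccc(OCc2ccccc2)c(OC)c1 | intermediate
9 | (R)-2-(4-benzyloxy-3-methoxybenzyl)-3-(tert-butyldiphenylsilyloxy)propanal | O=C[C@@H](CO[Si](c1ccccc1)(c1ccccc1)C(C)(C)C)Cc1ccc(OCc2ccccc2)c(OC)c1 | intermediate
10 | (S)-[2-(4-benzyloxy-3-methoxybenzyl)but-3-ynyloxy](tert-butyl)diphenylsilane | C#C[C@@H](CO[Si](c1ccccc1)(c1ccccc1)C(C)(C)C)Cc1ccc(OCc2ccccc2)c(OC)c1 | intermediate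
11 | 2-bromo-6-methoxyphenol | COc1cccc(Br)c1O | starting material
12 | 2-bromo-4-iodo-6-methoxyphenol | COc1cc(I)cc(Br)c1O | intermediate
13 | 2-benzyloxy-1-bromo-5-iodo-3-methoxybenzene | COc1cc(I)cc(Br)c1OCc1ccccc1 | intermediate
14 | (S)-[2-(4-benzyloxy-3-methoxybenzyl)-4-(4-benzyloxy-3-bromo-5-methoxyphenyl)but-3-ynyloxy](tert-butyl)diphenylsilane | COc1cc(C#C[C@@H](CO[Si](c2ccccc2)(c2ccccc2)C(C)(C)C)Cc2ccc(OCc3ccccc3)c(OC)c2)cc(Br)c1OCc1ccccc1 | intermediate
15 | (S)-2-(4-benzyloxy-3-methoxybenzyl)-4-(4-benzyloxy-3-bromo-5-methoxyphenyl)but-3-yn-1-ol | COc1cc(C#C[C@@H](CO)Cc2ccc(OCc3ccccc3)c(OC)c2)cc(Br)c1OCc1ccccc1 | intermediate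
16 | carbon monoxide | [C-]#[O+] | starting material
17 | (3E,4S)-3-(4-benzyloxy-3-bromo-5-methoxybenzylidene)-4-(4-benzyloxy-3-methoxybenzyl)oxolan-2-one | COc1cc(C[C@@H]2COC(=O)/C2=C/c2cc(OC)c(OCc3ccccc3)c(Br)c2)ccc1OCc1ccccc1 | intermediate
18 | (3R,4S)-cis-3-(4-benzyloxy-3-bromo-5-methoxybenzyl)-4-(4-benzyloxy-3-methoxybenzyl)oxolan-2-one (kinetic C3 epimer) | COc1cc(C[C@@H]2COC(=O)[C@@H]2Cc2cc(OC)c(OCc3ccccc3)c(Br)c2)ccc1OCc1ccccc1 | intermediate
19 | (3S,4S)-trans-3-(4-benzyloxy-3-bromo-5-methoxybenzyl)-4-(4-benzyloxy-3-methoxybenzyl)oxolan-2-one | COc1cc(C[C@@H]2COC(=O)[C@H]2Cc2cc(OC)c(OCc3ccccc3)c(Br)c2)ccc1OCc1ccccc1 | intermediate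
20 | (3S,4S)-3-(4-benzyloxy-3-ethenyl-5-methoxybenzyl)-4-(4-benzyloxy-3-methoxybenzyl)oxolan-2-one | COc1cc(C[C@@H]2COC(=O)[C@H]2Cc2cc(OC)c(OCc3ccccc3)c(C=C)c2)ccc1OCc1ccccc1 | intermediate
21 | 4-(benzyloxy)-3-methoxybenzoic acid | COc1cc(C(=O)O)ccc1OCc1ccccc1 | starting material
22 | 4-(benzyloxy)-3-methoxybenzoyl chloride | COc1cc(C(=O)Cl)ccc1OCc1ccccc1 | intermediate
23 | (3S,4S)-3-{4-benzyloxy-3-[(2R)-1-(4-benzyloxy-3-methoxyphenyl)-1-oxo-3-(4,4,5,5-tetramethyl-1,3,2-dioxaborolan-2-yl)propan-2-yl]-5-methoxybenzyl}-4-(4-benzyloxy-3-methoxybenzyl)oxolan-2-one | COc1cc(C[C@@H]2COC(=O)[C@H]2Cc2cc(OC)c(OCc3ccccc3)c([C@@H](CB3OC(C)(C)C(C)(C)O3)C(=O)c3ccc(OCc4ccccc4)c(OC)c3)c2)ccc1OCc1ccccc1 | intermediate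
24 | (3S,4S)-3-{4-benzyloxy-3-[(2S)-1-(4-benzyloxy-3-methoxyphenyl)-3-hydroxy-1-oxopropan-2-yl]-5-methoxybenzyl}-4-(4-benzyloxy-3-methoxybenzyl)oxolan-2-one | COc1cc(C[C@@H]2COC(=O)[C@H]2Cc2cc(OC)c(OCc3ccccc3)c([C@@H](CO)C(=O)c3ccc(OCc4ccccc4)c(OC)c3)c2)ccc1OCc1ccccc1 | intermediate
25 | (3S,4S)-3-{4-hydroxy-3-[(2S)-3-hydroxy-1-(4-hydroxy-3-methoxyphenyl)-1-oxopropan-2-yl]-5-methoxybenzyl}-4-(4-hydroxy-3-methoxybenzyl)oxolan-2-one (CNP0281222.1) | COc1cc(C[C@@H]2COC(=O)[C@H]2Cc2cc(OC)c(O)c([C@@H](CO)C(=O)c3ccc(O)c(OC)c3)c2)ccc1O | target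

**Step count**

Total: 19 steps. Longest linear sequence: 16 steps (steps 1–8, 11–15 and 17–19, from 1 to 25).

**Steps most likely to fail**

Step 17. The alkoxide base may enolise the lactone or the product ketone, leading to acylation at C3 or loss of configuration at the new centre, and facial control by the ligand may be weak on an ortho-alkoxy vinylarene. The fallback builds the arm by enolate chemistry instead. Setting out from bromide 19, palladium-catalysed ketone α-arylation (Pd(OAc)2, XPhos, K3PO4, toluene, 90 °C) with commercial 1-(4-benzyloxy-3-methoxyphenyl)ethanone would give the aryl benzyl ketone F1. TMSOTf and Et3N would give its (Z)-trimethylsilyl enol ether F2. An enantioselective Mukaiyama-type hydroxymethylation with aqueous formaldehyde, Sc(OTf)3 and a chiral 2,2'-bipyridine diol ligand would then rejoin the route at 24, so that steps 15, 17 and 18 are not needed.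

Step 13. The hydroxyl may attack the palladium-bound aryl alkyne directly (5-endo cycloisomerisation to a dihydrofuran), or insertion of the aryl-substituted internal alkyne may be too slow. The fallback carbonylates before the aryl group is attached. Setting out from silyl ether 10, TBAF would free the terminal alkynol F3. The same PdCl2(PPh3)2/SnCl2/CO conditions, applied to this unhindered terminal alkyne, would close the α-methylene lactone F4. A Heck arylation with iodide 13 (Pd(OAc)2, KOAc, DMF, 80 °C), selective for the C–I bond, would then give the (E)-arylidene lactone and rejoin the route at 17.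

Step 18. The ketone α-carbon may lose its configuration by enolisation, or the new β-hydroxy ketone may undergo β-elimination or retro-aldol cleavage in the basic peroxide medium. The fallback lowers the oxidation level of the ketone for the duration of the C–B oxidation. Setting out from 23, Luche reduction (NaBH4, CeCl3·7H2O, MeOH, −40 °C) would give the carbinol boronate F5 as a mixture of carbinol epimers, whose side-chain centre can no longer enolise. NaBO3·4H2O would then give the 1,3-diol F6, and MnO2 in CH2Cl2, which oxidises only the benzylic alcohol, would rejoin the route at 24.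

**Further compounds**

F1 | step 17 | (3S,4S)-3-{4-benzyloxy-3-[2-(4-benzyloxy-3-methoxyphenyl)-2-oxoethyl]-5-methoxybenzyl}-4-(4-benzyloxy-3-methoxybenzyl)oxolan-2-one | COc1cc(C[C@@H]2COC(=O)[C@H]2Cc2cc(OC)c(OCc3ccccc3)c(CC(=O)c3ccc(OCc4ccccc4)c(OC)c3)c2)ccc1OCc1ccccc1
F2 | step 17 | (Z)-trimethylsilyl enol ether of F1 | COc1cc(C[C@@H]2COC(=O)[C@H]2Cc2cc(OC)c(OCc3ccccc3)c(/C=C(\O[Si](C)(C)C)c3ccc(OCc4ccccc4)c(OC)c3)c2)ccc1OCc1ccccc1
F3 | step 13 | (S)-2-(4-benzyloxy-3-methoxybenzyl)but-3-yn-1-ol | C#C[C@@H](CO)Cc1ccc(OCc2ccccc2)c(OC)c1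
F4 | step 13 | (S)-4-(4-benzyloxy-3-methoxybenzyl)-3-methylideneoxolan-2-one | COc1cc(C[C@@H]2COC(=O)C2=C)ccc1OCc1ccccc1
F5 | step 18 | (3S,4S)-3-{4-benzyloxy-3-[(2R)-1-(4-benzyloxy-3-methoxyphenyl)-1-hydroxy-3-(4,4,5,5-tetramethyl-1,3,2-dioxaborolan-2-yl)propan-2-yl]-5-methoxybenzyl}-4-(4-benzyloxy-3-methoxybenzyl)oxolan-2-one, carbinol epimers | COc1cc(C[C@@H]2COC(=O)[C@H]2Cc2cc(OC)c(OCc3ccccc3)c([C@@H](CB3OC(C)(C)C(C)(C)O3)C(O)c3ccc(OCc4ccccc4)c(OC)c3)c2)ccc1OCc1ccccc1
F6 | step 18 | (3S,4S)-3-{4-benzyloxy-3-[(2S)-1-(4-benzyloxy-3-methoxyphenyl)-1,3-dihydroxypropan-2-yl]-5-methoxybenzyl}-4-(4-benzyloxy-3-methoxybenzyl)oxolan-2-one, carbinol epimers | COc1cc(C[C@@H]2COC(=O)[C@H]2Cc2cc(OC)c(OCc3ccccc3)c([C@@H](CO)C(O)c3ccc(OCc4ccccc4)c(OC)c3)c2)ccc1OCc1ccccc1
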